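The south-west run climbs straight.

in all of them: X 0.20 mM (held); D 26 µM

| charge | L | remark | time |
|---|---|---|---|
| south-west | 5 mM | the very flask that is asked about, followed so far |  |
| flask | 5.0 mM |  | 5.0 min |
south-west run (percent of the L charged)

| time / s | G / % |
|---|---|
| 10.0 | 4.3 |
| 12.0 | 5.3 |
| 20.0 | 8.9 |
| 25.0 | 10.7 |
| 30.0 | 12.9 |
| 40.0 | 17.1 |

(readings scatter by 0.5 percentage points)
- G at 5.0 min, in percent of the L charged
- concentration of J in solution at 5.0 min, in percent of saturation
- at the start none of J is dissolved
- on the list of suspects stand: X <-> J; L + J + D -> D + G; L <-> Z; 2 D <-> E; J + D <-> Q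

The south-west run is the asked flask followed early, so the estimate rests on two times. The first is the line time τ, the time G needs to reach the L charged at the slope of the run, taken from its last reading: τ = 234 s, a reading with that reading's scatter. The second is the asked 300 s, and their ratio is 1.28.

The straight line is the zero of the scale. With G zero order in L, the line holds and τ is shorter than the asked time, so this reckoning puts G at 100%. With G first order in L (pseudo-first-order, J and D steady), the same slope gives 72.3%. Both reckonings book each lost L as G, and this reckoning puts G between those two figures.

The forecast gives G 85% (72% to 100%) and J 90% of saturation (60% to 100%). Its own first-order figure is 75%, which differs from the one above: “A mixed case, or some catalyst held as E or Q, lies between these”.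

The flask gives G 41.8% and J 99.1% of saturation. Z then stands at 55.8% of the L charged, with L at 2.40%.

    X ⇌ J, rate k1*(csat - [J]) (kL = 0.480 s⁻¹)
    L + J + D → D + G (k = 2.90 × 10⁶ M⁻² s⁻¹)
    L ⇌ Z (K = 21.0, k = 0.00890 s⁻¹)
    2 D ⇌ E, settled at all times (K = 20000 M⁻¹)
    J + D ⇌ Q, settled at all times (K = 3300 M⁻¹)

In units of τ this flask has run 1.28 and gained on average 0.327 of the L charged per τ. The same flask read at 8.0 min has run 2.05 and gained on average 0.215 per τ, its G at 44.0%.

Readings and results are simulated with made-up constants.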